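The aryl ester C5–O bond is made last, from triene alcohol 22 and 4-O-silyl vanillic acid 25 (Yamaguchi), and one fluoride step then frees the phenol.
Feature used: with the carbocycle numbered C1 (=CH2), C2=C3, C4 (CMe2), C5 (CH–O), C6, C7, C8(Me)=C9, C10, C11, the atoms C8=C9–C10–C11–C1–C2 are the product pattern of an oxy-Cope shift once C2 is a ketone; cutting C10–C11 and rejoining C2–C8 folds the eleven-membered ring back to a 1,2-divinylcycloheptanol whose ring C2–C8 carries the C4 gem-dimethyl, the C5 oxygen and the C8 methyl.
After ring expansion the C1 enolate is methylenated through a Mannich base, and the C2 ketone is converted to the C2=C3 alkene (Luche reduction, carbonate, palladium-catalysed elimination toward C3).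
The cycloheptane is eucarvone (from carvone); C5 is set by catalytic asymmetric epoxidation of its γ,δ-alkene followed by SmI2 opening, and the two vinyl groups come from α-vinylation and vinylcerium addition.
Ring order: six-membered (carvone), seven-membered (eucarvone), eleven-membered (oxy-Cope, four atoms added), then the vanillate is attached.

Key step: step 11

Remark on numbering: eleven-membered compounds carry the target numbering given above; seven-membered compounds are numbered from the ketone carbon (C1), with the methyl-bearing carbon C2, the oxygenated carbon C5 and the gem-dimethyl carbon C6. TBS = tert-butyldimethylsilyl, TMS = trimethylsilyl.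

Step 1
Reactants: 1 (R)-carvone
Product: 2 carvone hydrobromide [(5R)-5-(2-bromopropan-2-yl)-2-methylcyclohex-2-en-1-one]
Conditions: HBr (33% in AcOH), 0–10 °C
Reagents that add atoms: hydrogen bromide, Br
Why: Markovnikov hydrobromination: the electron-rich 1,1-disubstituted isopropenyl alkene is protonated to a tertiary cation that captures bromide, while the electron-poor enone alkene does not react, and no stereocentre is formed.

Step 2
Reactants: 2 carvone hydrobromide
Product: 4 eucarvone (2,6,6-trimethylcyclohepta-2,4-dien-1-one), via carenone 3 (not isolated)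
Conditions: KOH, MeOH, reflux
Reagents that add atoms: none
Why: Intramolecular enolate alkylation followed by base-induced ring opening (the classical carvone-to-eucarvone rearrangement): the α'-enolate displaces the tertiary bromide to close the cyclopropane of 3, whose dienolate opens the three-membered ring to the cycloheptadienone, and the only stereocentre of the carvone is destroyed on the way.

Step 3
Reactants: 4 eucarvone
Product: 5 (4R,5S)-4,5-epoxy-2,6,6-trimethylcyclohept-2-en-1-one
Conditions: (R,R)-(salen)MnCl [(R,R)-N,N'-bis(3,5-di-tert-butylsalicylidene)-1,2-cyclohexanediaminomanganese chloride] (5 mol%), 4-phenylpyridine N-oxide, aq. NaOCl (pH 11.3), CH2Cl2, 0 °C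
Reagents that add atoms: sodium hypochlorite, [Na+].[O-]Cl
Why: Jacobsen–Katsuki epoxidation: the oxo-manganese species transfers oxygen to the electron-richer cis-disubstituted γ,δ-alkene (the α,β-alkene is carbonyl-deactivated), an olefin flanked by a quaternary carbon and a conjugating vinyl group just as in the 2,2-dimethylchromenes that are model substrates, so that the chiral salen ligand fixes both epoxide carbons in one face-selective event; the (R,R)-complex is chosen by analogy with the chromene series and the sense is to be checked by Mosher analysis of 6, the (S,S)-complex being used if the opposite face is found.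

Step 4
Reactants: 5 (4R,5S)-4,5-epoxy-2,6,6-trimethylcyclohept-2-en-1-one
Product: 6 (5R)-5-hydroxy-2,6,6-trimethylcyclohept-3-en-1-one (C2 epimers)
Conditions: SmI2 (2.2 equiv), THF/MeOH, −90 °C
Reagents that add atoms: none
Why: SmI2 reduction of a γ,δ-epoxy enone: two single-electron transfers generate a dienolate that expels the γ-oxygen (C4–O), so the C5–O bond and its configuration are untouched, and α-protonation by methanol gives the δ-hydroxy β,γ-enone whose alkene position and C2 configuration are of no consequence.

Step 5
Reactants: 6 (5R)-5-hydroxy-2,6,6-trimethylcyclohept-3-en-1-one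
Product: 7 (5R)-5-(tert-butyldimethylsilyloxy)-2,6,6-trimethylcyclohept-3-en-1-one (C2 epimers)
Conditions: TBSOTf, 2,6-lutidine, CH2Cl2, −78 to 0 °C
Reagents that add atoms: tert-butyldimethylsilyl triflate, CC(C)(C)[Si](C)(C)OS(=O)(=O)C(F)(F)F
Why: Silylation with the silyl triflate, reactive enough for the neopentyl secondary alcohol next to the gem-dimethyl carbon and able to drain any transannular hemiketal form, gives the TBS ether without touching C5.

Step 6
Reactants: 7 (5R)-5-(tert-butyldimethylsilyloxy)-2,6,6-trimethylcyclohept-3-en-1-one
Product: 8 (5R)-5-(tert-butyldimethylsilyloxy)-2,6,6-trimethylcycloheptan-1-one (C2 epimers)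
Conditions: H2 (1 atm), 5% Pd/C, EtOAc, rt
Reagents that add atoms: none
Why: Heterogeneous catalytic hydrogenation saturates the cis-disubstituted ring alkene (or its conjugated isomer) in a non-protic solvent that spares the silyl ether, and the C2 methyl epimers formed are both usable because C2 is planarised in the next step.

Step 7
Reactants: 8 (5R)-5-(tert-butyldimethylsilyloxy)-2,6,6-trimethylcycloheptan-1-one
Product: 9 (5R)-5-(tert-butyldimethylsilyloxy)-2,6,6-trimethyl-1-(trimethylsilyloxy)cyclohept-1-ene
Conditions: TMSCl, NaI, Et3N, MeCN, rt; pentane extraction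
Reagents that add atoms: chlorotrimethylsilane, C[Si](C)(C)Cl
Why: Silyl enol ether formation under equilibrating conditions (iodotrimethylsilane generated in situ with triethylamine) gives the more substituted C1=C2 enol ether, the isomer toward C7 being disfavoured by the adjacent gem-dimethyl group, which fixes the site of the next C–C bond.

Step 8
Reactants: 9 (5R)-5-(tert-butyldimethylsilyloxy)-2,6,6-trimethyl-1-(trimethylsilyloxy)cyclohept-1-ene
Product: 11 (5R)-5-(tert-butyldimethylsilyloxy)-2,6,6-trimethyl-2-[2-(phenylsulfinyl)ethyl]cycloheptan-1-one (diastereomers at C2 and sulfur), via lithium enolate 10 (not isolated)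
Conditions: MeLi, THF, 0 °C; then phenyl vinyl sulfoxide, −78 to −20 °C; H2O quench
Reagents that add atoms: phenyl vinyl sulfoxide, C=CS(=O)c1ccccc1
Why: Methyllithium cleaves the O–Si bond to the regiodefined lithium enolate 10, which undergoes Michael addition to phenyl vinyl sulfoxide (a vinyl cation equivalent) at the methyl-bearing carbon to build the quaternary centre as both epimers, a mixture that is acceptable because this carbon becomes sp2 in step 11.

Step 9
Reactants: 11 (5R)-5-(tert-butyldimethylsilyloxy)-2,6,6-trimethyl-2-[2-(phenylsulfinyl)ethyl]cycloheptan-1-one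
Product: 12 (5R)-5-(tert-butyldimethylsilyloxy)-2,6,6-trimethyl-2-vinylcycloheptan-1-one (both C2 epimers)
Conditions: xylene, CaCO3, 140 °C
Reagents that add atoms: none
Why: Thermal syn-elimination of benzenesulfenic acid (sulfoxide pyrolysis) can only take a hydrogen from the CH2 attached to the quaternary carbon, so the terminal vinyl group results and the quaternary centre is untouched.

Step 10
Reactants: 12 (5R)-5-(tert-butyldimethylsilyloxy)-2,6,6-trimethyl-2-vinylcycloheptan-1-one
Product: 13 (5R)-5-(tert-butyldimethylsilyloxy)-2,6,6-trimethyl-1,2-divinylcycloheptan-1-ol with the two vinyl groups trans (drawn epimer: C1–OH, C2–vinyl and C5–OSi on one face; its partner epimeric at both C1 and C2 is carried along)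
Conditions: CeCl3 (anhydrous), CH2=CHMgBr, THF, −78 to 0 °C; H2O quench; chromatography
Reagents that add atoms: vinylmagnesium bromide, C=C[Mg]Br
Why: Organocerium 1,2-addition (Imamoto conditions) adds the vinyl group to the hindered ketone with little enolisation; the carbinol centre is set under weak substrate control, so a mixture is expected from which the isomers having the new vinyl trans to the resident vinyl (one from each C2 epimer) are separated by chromatography and pooled, the cis isomers being set aside.

Step 11
Reactants: 13 trans-1,2-divinylcycloheptanol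
Product: 16 Mannich base (5R,8E)-1-[(dimethylamino)methyl]-5-(tert-butyldimethylsilyloxy)-4,4,8-trimethylcycloundec-8-en-2-one (C1 epimers), via potassium alkoxide 14 (not isolated), via potassium enolate 15 (not isolated)
Conditions: KH, 18-crown-6, THF, 0 °C to rt; then enolate solution transferred onto CH2=NMe2+ I− in THF, −78 °C to rt
Reagents that add atoms: N,N-dimethylmethyleneiminium iodide (Eschenmoser's salt), C=[N+](C)C.[I-]
Why: KH with 18-crown-6 gives the naked potassium alkoxide 14, whose charge-accelerated [3,3] sigmatropic shift through a chair transition state cleaves the cycloheptane bond between the carbinol carbon (C2 of the target) and the quaternary carbon (C8) while the two vinyl termini join as C10–C11, giving the C8=C9 alkene and the C1=C2 potassium enolate 15, which is C-aminomethylated at C1 by the iminium salt. The closest known reaction type is the anionic oxy-Cope ring expansion of 1,2-divinylcycloalkanols to cycloalk-5-enones with electrophilic capture of the enolate, best known for the cyclohexanol-to-cyclodecenone (germacrane) case. The eleven-membered ring is closed by four-atom ring enlargement, the new C10–C11 bond forming inside a six-centre array already tethered by the seven-membered ring, so this is not an end-to-end macrocyclisation and needs no high dilution, and enolate formation pays for the strain of the E-cycloundecene. No stereocentre of consequence is created: the carbinol and quaternary centres become sp2, the C1 centre of 16 forms without control and is erased in step 12, and C5 is a spectator whose C–O bond is not touched. The selectivity needed is the E geometry at C8=C9, which requires a chair with the ring bond C8–C7 pseudo-equatorial and the C8 methyl pseudo-axial; the trans-divinyl arrangement of 13 secures it, because with the two vinyl groups gauche both ring bonds (C8–C7 and C2–C3) sit pseudo-equatorial, whereas the alternative chair would need them antiperiplanar, which a seven-membered ring cannot span. The regiochemistry of the later functionalisation is secured because the rearrangement generates the enolate only toward C1.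

Step 12
Reactants: 16 Mannich base
Product: 18 (5R,8E)-5-(tert-butyldimethylsilyloxy)-4,4,8-trimethyl-1-methylenecycloundec-8-en-2-one, via methiodide 17 (not isolated)
Conditions: MeI, MeOH, rt; then aq. NaHCO3, CH2Cl2, rt
Reagents that add atoms: none
Why: Exhaustive N-methylation followed by E1cB loss of trimethylamine from the β-ammonium ketone (Mannich methylenation) gives the exocyclic enone and removes the uncontrolled C1 stereocentre.

Step 13
Reactants: 18 (5R,8E)-5-(tert-butyldimethylsilyloxy)-4,4,8-trimethyl-1-methylenecycloundec-8-en-2-one
Product: 19 (5R,8E)-5-(tert-butyldimethylsilyloxy)-4,4,8-trimethyl-1-methylenecycloundec-8-en-2-ol (C2 epimers)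
Conditions: NaBH4, CeCl3·7H2O, MeOH, −20 °C
Reagents that add atoms: none
Why: Luche reduction: cerium-assisted borohydride delivers hydride 1,2 to the carbonyl and not to the exposed exocyclic enone terminus, and the configuration of the new carbinol is irrelevant because C2 becomes sp2 in step 15.

Step 14
Reactants: 19 (5R,8E)-5-(tert-butyldimethylsilyloxy)-4,4,8-trimethyl-1-methylenecycloundec-8-en-2-ol
Product: 20 methyl carbonate of 19 at the C2 oxygen (C2 epimers)
Conditions: ClCO2Me, pyridine, DMAP (cat.), CH2Cl2, 0 °C to rt
Reagents that add atoms: methyl chloroformate, COC(=O)Cl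
Why: Acylation of the secondary allylic alcohol with methyl chloroformate under pyridine/DMAP catalysis installs a carbonate that ionises readily on zerovalent palladium and releases its own base.

Step 15
Reactants: 20 allylic methyl carbonate
Product: 21 (2E,5R,8E)-5-(tert-butyldimethylsilyloxy)-4,4,8-trimethyl-1-methylenecycloundeca-2,8-diene
Conditions: Pd(OAc)2 (5 mol%), PBu3 (20 mol%), 1,4-dioxane, reflux
Reagents that add atoms: none
Why: Palladium-catalysed elimination of an allylic carbonate (Tsuji diene synthesis): zerovalent palladium formed in situ ionises the carbonate with loss of CO2 to a π-allyl complex over C2, C1 and the exocyclic carbon, methoxide acts as the base, and since hydrogens β to an allyl terminus exist only on C3 (C4 is quaternary and the exocyclic terminus has no further neighbour) the conjugated C2=C3/C1=CH2 diene must form, with E geometry expected because a Z alkene would press the C4 gem-dimethyl group against C1.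

Step 16
Reactants: 21 (2E,5R,8E)-5-(tert-butyldimethylsilyloxy)-4,4,8-trimethyl-1-methylenecycloundeca-2,8-diene
Product: 22 (2E,5R,8E)-4,4,8-trimethyl-1-methylenecycloundeca-2,8-dien-5-ol
Conditions: TBAF, THF, rt to 50 °C
Reagents that add atoms: none
Why: Fluoride-induced Si–O cleavage, driven by the strong Si–F bond, frees the C5 hydroxyl without affecting the triene or the stereocentre.

Step 17
Reactants: 23 vanillic acid
Product: 25 4-(tert-butyldimethylsilyloxy)-3-methoxybenzoic acid, via bis-silyl vanillate 24 (not isolated)
Conditions: TBSCl (2.4 equiv), imidazole, DMF, rt; then AcOH/THF/H2O, rt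
Reagents that add atoms: tert-butyldimethylsilyl chloride, CC(C)(C)[Si](C)(C)Cl
Why: Silylation of both the phenol and the carboxylic acid followed by mild acidic hydrolysis, which cleaves the far more labile silyl ester selectively, leaves the aryl silyl ether in place.

Step 18
Reactants: 22 (2E,5R,8E)-4,4,8-trimethyl-1-methylenecycloundeca-2,8-dien-5-ol and 25 4-(tert-butyldimethylsilyloxy)-3-methoxybenzoic acid
Product: 27 (2E,5R,8E)-4,4,8-trimethyl-1-methylenecycloundeca-2,8-dien-5-yl 4-(tert-butyldimethylsilyloxy)-3-methoxybenzoate, via mixed anhydride 26 (not isolated)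
Conditions: 2,4,6-Cl3C6H2COCl, Et3N, THF, rt; then 22, DMAP, toluene, rt to 60 °C
Reagents that add atoms: none
Why: Yamaguchi esterification: the mixed anhydride 26 is opened by DMAP at the less hindered aroyl carbonyl and the resulting acylpyridinium acylates the hindered neopentyl C5 alcohol, the C5–O bond staying intact so that the (R) configuration is retained.

Step 19
Reactants: 27 silyl-protected vanillate ester
Product: 28 target, (2E,5R,8E)-4,4,8-trimethyl-1-methylenecycloundeca-2,8-dien-5-yl 4-hydroxy-3-methoxybenzoate
Conditions: TBAF, AcOH, THF, 0 °C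
Reagents that add atoms: none
Why: Buffered fluoride removes the aryl silyl ether, the most labile silyl group because phenoxide is a good leaving group, while acetic acid protonates the phenoxide so that neither the aryl ester nor the triene is attacked.

Compound list
1 | (R)-carvone [(5R)-2-methyl-5-(prop-1-en-2-yl)cyclohex-2-en-1-one] | CC1=CC[C@H](CC1=O)C(C)=C | starting material
2 | carvone hydrobromide [(5R)-5-(2-bromopropan-2-yl)-2-methylcyclohex-2-en-1-one] | CC1=CC[C@H](CC1=O)C(C)(C)Br | intermediate
3 | carenone (cis-fused 3,7,7-trimethylbicyclo[4.1.0]hept-3-en-2-one) | CC1=CC[C@@H]2[C@H](C1=O)C2(C)C | intermediate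
4 | eucarvone (2,6,6-trimethylcyclohepta-2,4-dien-1-one) | CC1=CC=CC(C)(C)CC1=O | intermediate
5 | (4R,5S)-4,5-epoxy-2,6,6-trimethylcyclohept-2-en-1-one | O=C1CC(C)(C)[C@@H]2O[C@@H]2C=C1C | intermediate
6 | (5R)-5-hydroxy-2,6,6-trimethylcyclohept-3-en-1-one (C2 epimers) | O=C1CC(C)(C)[C@H](O)C=CC1C | intermediate
7 | (5R)-5-(tert-butyldimethylsilyloxy)-2,6,6-trimethylcyclohept-3-en-1-one (C2 epimers) | O=C1CC(C)(C)[C@H](O[Si](C)(C)C(C)(C)C)C=CC1C | intermediate
8 | (5R)-5-(tert-butyldimethylsilyloxy)-2,6,6-trimethylcycloheptan-1-one (C2 epimers) | O=C1CC(C)(C)[C@H](O[Si](C)(C)C(C)(C)C)CCC1C | intermediate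
9 | (5R)-5-(tert-butyldimethylsilyloxy)-2,6,6-trimethyl-1-(trimethylsilyloxy)cyclohept-1-ene | C[Si](C)(C)OC1=C(C)CC[C@@H](O[Si](C)(C)C(C)(C)C)C(C)(C)C1 | intermediate
10 | lithium C1=C2 enolate of 8 | [Li+].[O-]C1=C(C)CC[C@@H](O[Si](C)(C)C(C)(C)C)C(C)(C)C1 | intermediate
11 | (5R)-5-(tert-butyldimethylsilyloxy)-2,6,6-trimethyl-2-[2-(phenylsulfinyl)ethyl]cycloheptan-1-one (diastereomers at C2 and sulfur) | O=C1CC(C)(C)[C@H](O[Si](C)(C)C(C)(C)C)CCC1(C)CCS(=O)c1ccccc1 | intermediate
12 | (5R)-5-(tert-butyldimethylsilyloxy)-2,6,6-trimethyl-2-vinylcycloheptan-1-one (both C2 epimers) | O=C1CC(C)(C)[C@H](O[Si](C)(C)C(C)(C)C)CCC1(C)C=C | intermediate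
13 | (5R)-5-(tert-butyldimethylsilyloxy)-2,6,6-trimethyl-1,2-divinylcycloheptan-1-ol, vinyl groups trans (drawn: C1–OH, C2–vinyl and C5–OSi on one face; the epimer inverted at both C1 and C2 is used alike) | C=C[C@@]1(O)CC(C)(C)[C@H](O[Si](C)(C)C(C)(C)C)CC[C@]1(C)C=C | intermediate
14 | potassium alkoxide of 13 | C=C[C@@]1([O-])CC(C)(C)[C@H](O[Si](C)(C)C(C)(C)C)CC[C@]1(C)C=C.[K+] | intermediate
15 | potassium C1=C2 enolate of (5R,8E)-5-(tert-butyldimethylsilyloxy)-4,4,8-trimethylcycloundec-8-en-2-one | C1/C([O-])=C/CC/C=C(\C)CC[C@@H](O[Si](C)(C)C(C)(C)C)C1(C)C.[K+] | intermediate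
16 | (5R,8E)-1-[(dimethylamino)methyl]-5-(tert-butyldimethylsilyloxy)-4,4,8-trimethylcycloundec-8-en-2-one (C1 epimers) | CN(C)CC1C(=O)CC(C)(C)[C@H](O[Si](C)(C)C(C)(C)C)CC/C(C)=C/CC1 | intermediate
17 | trimethylammonium iodide (methiodide) of 16 | C[N+](C)(C)CC1C(=O)CC(C)(C)[C@H](O[Si](C)(C)C(C)(C)C)CC/C(C)=C/CC1.[I-] | intermediate
18 | (5R,8E)-5-(tert-butyldimethylsilyloxy)-4,4,8-trimethyl-1-methylenecycloundec-8-en-2-one | C=C1C(=O)CC(C)(C)[C@H](O[Si](C)(C)C(C)(C)C)CC/C(C)=C/CC1 | intermediate
19 | (5R,8E)-5-(tert-butyldimethylsilyloxy)-4,4,8-trimethyl-1-methylenecycloundec-8-en-2-ol (C2 epimers) | C=C1C(O)CC(C)(C)[C@H](O[Si](C)(C)C(C)(C)C)CC/C(C)=C/CC1 | intermediate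
20 | methyl carbonate of 19 (C2 epimers) | C=C1C(OC(=O)OC)CC(C)(C)[C@H](O[Si](C)(C)C(C)(C)C)CC/C(C)=C/CC1 | intermediate
21 | (2E,5R,8E)-5-(tert-butyldimethylsilyloxy)-4,4,8-trimethyl-1-methylenecycloundeca-2,8-diene | C=C1/C=C/C(C)(C)[C@H](O[Si](C)(C)C(C)(C)C)CC/C(C)=C/CC1 | intermediate
22 | (2E,5R,8E)-4,4,8-trimethyl-1-methylenecycloundeca-2,8-dien-5-ol | C=C1/C=C/C(C)(C)[C@H](O)CC/C(C)=C/CC1 | intermediate
23 | vanillic acid (4-hydroxy-3-methoxybenzoic acid) | COc1cc(C(=O)O)ccc1O | starting material
24 | tert-butyldimethylsilyl 4-(tert-butyldimethylsilyloxy)-3-methoxybenzoate | COc1cc(C(=O)O[Si](C)(C)C(C)(C)C)ccc1O[Si](C)(C)C(C)(C)C | intermediate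
25 | 4-(tert-butyldimethylsilyloxy)-3-methoxybenzoic acid | COc1cc(C(=O)O)ccc1O[Si](C)(C)C(C)(C)C | intermediate
26 | mixed anhydride of 25 and 2,4,6-trichlorobenzoic acid | COc1cc(C(=O)OC(=O)c2c(Cl)cc(Cl)cc2Cl)ccc1O[Si](C)(C)C(C)(C)C | intermediate
27 | (2E,5R,8E)-4,4,8-trimethyl-1-methylenecycloundeca-2,8-dien-5-yl 4-(tert-butyldimethylsilyloxy)-3-methoxybenzoate | C=C1/C=C/C(C)(C)[C@H](OC(=O)c2ccc(O[Si](C)(C)C(C)(C)C)c(OC)c2)CC/C(C)=C/CC1 | intermediate
28 | CNP0416843.1, (2E,5R,8E)-4,4,8-trimethyl-1-methylenecycloundeca-2,8-dien-5-yl 4-hydroxy-3-methoxybenzoate | C=C1/C=C/C(C)(C)[C@H](OC(=O)c2ccc(O)c(OC)c2)CC/C(C)=C/CC1 | target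

Total step count: 19
Longest linear sequence: 18 steps (steps 1–16, 18 and 19; step 17 is the one-step vanillate branch)

Steps most likely to fail

Step 3. Oxygen transfer may proceed with insufficient face selectivity (a stepwise radical pathway on the dienone would erode it) or partly at the wrong site, so that the C5 centre is not obtained in usable enantiopurity.
Fallback: this sets out from 4 and replaces catalyst control by separation of diastereomers.
- Buffered mCPBA (NaHCO3, CH2Cl2, 0 °C) should give the racemic cis-4,5-epoxy-2,6,6-trimethylcyclohept-2-en-1-one F1.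
- SmI2 as in step 4 opens it to racemic 5-hydroxy-2,6,6-trimethylcyclohept-3-en-1-one F2.
- DBU moves the alkene into conjugation to give racemic 5-hydroxy-2,6,6-trimethylcyclohept-2-en-1-one F3, which has a single stereocentre.
- Esterification with (S)-O-methylmandelic acid (DCC, DMAP) gives two diastereomers; chromatography should deliver the (5R)-configured (S)-O-methylmandelate of the conjugated hydroxy enone F4, assigned by the mandelate anisotropy model.
- Hydrogenation (H2, Pd/C, EtOAc) gives the saturated mandelate ketone F5, so that the acyloxy group can no longer be lost by vinylogous elimination.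
- K2CO3 in MeOH releases (5R)-5-hydroxy-2,6,6-trimethylcycloheptan-1-one F6.
- TBSOTf/2,6-lutidine silylates F6, which comes back to the route at 8.

Step 8. Conjugate addition of the hindered tetrasubstituted enolate may be slow, and proton transfer between the adduct anion and unreacted enolate may return ketone 8 or scramble the enolate toward C7.
Fallback: this sets out from 9 and replaces the Michael addition/pyrolysis pair by a cross-coupling. The lithium enolate 10 is generated as before and coupled with vinyl bromide under zerovalent palladium catalysis (Pd2(dba)3, P(t-Bu)3, THF, rt to 50 °C), a palladium-catalysed ketone α-vinylation. It comes back to the route directly at 12 and makes no new compound (F0).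

Step 15. The π-allyl palladium intermediate may be captured by methoxide to give an allyl methyl ether, or palladium hydride may isomerise the exocyclic diene or erode the C2=C3 geometry.
Fallback: this sets out from 19 and uses a metal-free thermal syn-elimination. Burgess reagent (methyl N-(triethylammoniosulfonyl)carbamate, benzene, 50–70 °C) converts the alcohol into the triethylammonium N-(methoxycarbonyl)sulfamate ester of 19 F7. This ester eliminates intramolecularly through the C3 hydrogen, the only β-hydrogen available, and comes back to the route at 21.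

Further compounds
F1 | step 3 | racemic cis-4,5-epoxy-2,6,6-trimethylcyclohept-2-en-1-one | O=C1CC(C)(C)C2OC2C=C1C
F2 | step 3 | racemic 5-hydroxy-2,6,6-trimethylcyclohept-3-en-1-one | O=C1CC(C)(C)C(O)C=CC1C
F3 | step 3 | racemic 5-hydroxy-2,6,6-trimethylcyclohept-2-en-1-one | O=C1CC(C)(C)C(O)CC=C1C
F4 | step 3 | (5R)-configured (S)-O-methylmandelate of the conjugated hydroxy enone | O=C1CC(C)(C)[C@H](OC(=O)[C@@H](OC)c2ccccc2)CC=C1C
F5 | step 3 | saturated mandelate ketone (C2 epimers) | O=C1CC(C)(C)[C@H](OC(=O)[C@@H](OC)c2ccccc2)CCC1C
F6 | step 3 | (5R)-5-hydroxy-2,6,6-trimethylcycloheptan-1-one (C2 epimers) | O=C1CC(C)(C)[C@H](O)CCC1C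
F0 | step 8 | none | none
F7 | step 15 | triethylammonium N-(methoxycarbonyl)sulfamate ester of 19 | C=C1C(OS(=O)(=O)[N-]C(=O)OC)CC(C)(C)[C@H](O[Si](C)(C)C(C)(C)C)CC/C(C)=C/CC1.CC[NH+](CC)CC
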